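The lactone O–C6 bond is cut first, with allylic transposition, which turns the target into an isomeric epoxy acid. The next cuts are C5=C6 (ring-closing metathesis), C2–C3 (sp–sp2 coupling), the C8–O ester bond (inversion) and C7–C8 (carbonyl allylation).
In the ten-membered ring, O–C3–C4(CH3)=C5–C6–O is a (Z)-2-ene-1,4-dioxygen pattern, and the C12 carboxyl group sits on C7, next to C6. That pattern results when a carboxylate that can only close the five-membered ring O, C12, C11, C7, C6 opens, in a syn-1,4 sense, a C3–C4 oxirane carrying a C5=C6 vinyl group.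
In the forward direction a C8–C10/C1–C2 alkynal, a five-carbon dienoate bromide (C6, C7, C11–C13) and a four-carbon iodoalkenol (C3–C5, C15) are joined to one chain. The C3–C4 and C1–C2 oxiranes are made on the chain, the carbocycle closes at C5=C6, and the lactone closes last, with no hydroxyl protecting group.
C10 and C3/C4 come from two Sharpless epoxidations, and C7/C8 from a ligand-controlled chromium allylation followed by Mitsunobu inversion at C8 with angelic acid. C1/C2 come from a hydroxyl-directed epoxidation, 5Z from ring strain, and C6 and the 4Z alkene from C4-to-C6 chirality transfer in the key step.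

Key step: step 18

Numbering: germacrane numbers of the target are used for all intermediates. The ring is C1–C10: C1/C2 oxirane, C3 carbinol, C4=C5, C6 lactone carbinol, C7, C8 angelate, C9, C10 tertiary carbinol. C11–C13 is the acrylate unit, C14 the methyl on C10, C15 the methyl on C4.
Assumption: the (S,S)-ligand of step 7 is taken to direct the allylchromium reagent to the Si face of the aldehyde; if its sense is the opposite, the (R,R)-ligand is used.

Step 1
Reactants: 1 (E)-3-methylpent-2-en-4-yn-1-ol
Product: 2 [(2S,3S)-3-ethynyl-3-methyloxiran-2-yl]methanol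
Conditions: Ti(OiPr)4 (10 mol %), L-(+)-diethyl tartrate (12 mol %), t-BuOOH, 4 Å MS, CH2Cl2, −20 °C
Reagents that add atoms: tert-butyl hydroperoxide, CC(C)(C)OO
Why: Sharpless asymmetric epoxidation of an E-trisubstituted allylic alcohol: with L-(+)-tartrate the oxygen enters as it does with geraniol and gives the (2S,3S)-oxirane, which fixes the C10–O bond in the configuration of the target, while the alkyne is not touched.

Step 2
Reactants: 2 [(2S,3S)-3-ethynyl-3-methyloxiran-2-yl]methanol
Product: 3 (3R)-3-methylpent-4-yne-1,3-diol
Conditions: NaAlH2(OCH2CH2OMe)2, THF, −20 to 0 °C; aq. potassium sodium tartrate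
Reagents that add atoms: none
Why: Directed reductive opening of a 2,3-epoxy alcohol: the aluminium alkoxide at O8 delivers hydride to the neighbouring secondary carbon C9, so the 1,3-diol forms with the tertiary C10–O bond and its configuration intact, and the terminal alkyne, held as its aluminium acetylide, is not hydroaluminated at this temperature.

Step 3
Reactants: 3 (3R)-3-methylpent-4-yne-1,3-diol
Product: 4 (3R)-3-hydroxy-3-methylpent-4-ynal
Conditions: TEMPO (10 mol %), PhI(OAc)2, CH2Cl2, rt; used without storage
Reagents that add atoms: none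
Why: Oxoammonium (TEMPO) oxidation takes only the primary alcohol, the tertiary propargylic alcohol cannot be oxidised, and the nearly neutral medium avoids retro-aldol cleavage of the β-hydroxy aldehyde.

Step 4
Reactants: 5 acryloyl chloride; 6 2-(trimethylsilyl)ethanol
Product: 7 2-(trimethylsilyl)ethyl acrylate
Conditions: Et3N, CH2Cl2, 0 °C
Reagents that add atoms: none
Why: O-acylation of a primary alcohol with an acid chloride gives an ester that fluoride can remove later without acid or hydroxide.

Step 5
Reactants: 7 2-(trimethylsilyl)ethyl acrylate; 8 acrolein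
Product: 9 racemic 2-(trimethylsilyl)ethyl 3-hydroxy-2-methylidenepent-4-enoate
Conditions: DABCO (20 mol %), excess 7, neat, rt
Reagents that add atoms: none
Why: Morita–Baylis–Hillman reaction in which the ammonium enolate of the acrylate, kept in excess, adds to the aldehyde group of acrolein; the carbinol stereocentre is lost in step 6, so the racemate suffices.

Step 6
Reactants: 9 racemic 2-(trimethylsilyl)ethyl 3-hydroxy-2-methylidenepent-4-enoate
Product: 10 2-(trimethylsilyl)ethyl (2Z)-2-(bromomethyl)penta-2,4-dienoate
Conditions: PBr3, Et2O, 0 °C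
Reagents that add atoms: phosphorus tribromide, BrP(Br)Br
Why: Allylic bromination with SN2' transposition of a Morita–Baylis–Hillman alcohol gives the conjugated dienoate with the vinyl group trans to the ester (Z), which is the usual thermodynamic outcome for such esters.

Step 7
Reactants: 4 (3R)-3-hydroxy-3-methylpent-4-ynal; 10 2-(trimethylsilyl)ethyl (2Z)-2-(bromomethyl)penta-2,4-dienoate
Product: 12 (7R,8R,10R)-syn hydroxy ester, via C8 trimethylsilyl ether 11 (not isolated)
Conditions: CrCl2 (10 mol %), (S,S)-1,8-bis(4-isopropyl-4,5-dihydrooxazol-2-yl)-3,6-diphenylcarbazole (12 mol %), iPr2NEt (30 mol %), Mn, Me3SiCl, THF, rt; then 1 M HCl, THF, 0 °C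
Reagents that add atoms: chlorotrimethylsilane, C[Si](C)(C)Cl (its silyl group is carried only by 11)
Why: Catalytic asymmetric Nozaki–Hiyama–Kishi-type 2-(alkoxycarbonyl)allylation: the allylchromium reagent from 10 adds through its γ-carbon C7 in a chair transition state with the vinyl group, cis to CH2–Cr, axial, which gives the C7/C8 syn relation, the tridentate ligand directs attack to the Si face of the aldehyde (7R,8R) over the weak bias of remote C10, and silylation of the chromium alkoxide turns the catalyst over and prevents closure of an 8,12-lactone.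

Step 8
Reactants: 12 (7R,8R,10R)-syn hydroxy ester; 13 angelic acid [(2Z)-2-methylbut-2-enoic acid]
Product: 14 (7R,8S,10R)-angelate alkyne
Conditions: PPh3, DIAD, toluene, 0 °C to rt
Reagents that add atoms: none
Why: Mitsunobu esterification: angelate displaces the C8 oxyphosphonium group in an SN2 process with inversion (8R to 8S), which turns the syn adduct into the anti C7/C8 relation of the target and installs the Z-ester under neutral conditions that do not isomerise it, while the tertiary C10 hydroxyl group cannot be activated.

Step 9
Reactants: 15 prop-2-yn-1-ol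
Product: 17 (Z)-3-iodo-2-methylprop-2-en-1-ol, via alkenylmagnesium alkoxide 16 (not isolated)
Conditions: MeMgBr (2.2 equiv), CuI (10 mol %), Et2O, −10 °C to rt; then I2, THF, 0 °C
Reagents that add atoms: methylmagnesium bromide, C[Mg]Br; iodine, II
Why: Copper-catalysed anti-carbomagnesiation of the propargylic magnesium alkoxide puts methyl on the inner carbon and magnesium on the terminal carbon cis to CH2O in a five-membered chelate, and iodinolysis with retention gives the Z-iodoalkene, that is the C3–C5/C15 unit with the future C2 position cis to C5.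

Step 10
Reactants: 14 (7R,8S,10R)-angelate alkyne; 17 (Z)-3-iodo-2-methylprop-2-en-1-ol
Product: 18 (3Z)-enynol
Conditions: PdCl2(PPh3)2 (3 mol %), CuI (6 mol %), Et3N, THF, rt
Reagents that add atoms: none
Why: Sonogashira coupling forms C2–C3 at room temperature with retention of the alkene geometry and faster than any Heck reaction of the terminal alkenes, and the tertiary amine base cannot add irreversibly to the acrylate.

Step 11
Reactants: 18 (3Z)-enynol
Product: 19 (3S,4R)-alkynyl oxirane
Conditions: Ti(OiPr)4 (15 mol %), D-(−)-diethyl tartrate (18 mol %), t-BuOOH, 4 Å MS, CH2Cl2, −20 °C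
Reagents that add atoms: tert-butyl hydroperoxide, CC(C)(C)OO
Why: Sharpless asymmetric epoxidation: only the alkene of the primary allylic alcohol is activated by the titanium tartrate complex, and D-(−)-tartrate (the mirror-image sense of step 1) gives the (3S,4R)-oxirane under reagent control, with C2 and C5 cis as in the Z-alkene.

Step 12
Reactants: 19 (3S,4R)-alkynyl oxirane
Product: 20 (1Z)-alkenyl oxirane
Conditions: H2 (1 atm), Pd/CaCO3 poisoned with Pb(OAc)2, quinoline, EtOAc, rt, stopped after one equivalent of H2
Reagents that add atoms: none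
Why: Syn semihydrogenation over lead-poisoned palladium gives the Z C1=C2 alkene, because the alkyne binds far more strongly than the vinyl, acrylate and angelate alkenes for as long as it is present.

Step 13
Reactants: 20 (1Z)-alkenyl oxirane
Product: 21 (1R,2S,3S,4R)-bis-oxirane alcohol
Conditions: VO(acac)2 (5 mol %), t-BuOOH, CH2Cl2, 0 °C
Reagents that add atoms: tert-butyl hydroperoxide, CC(C)(C)OO
Why: Hydroxyl-directed vanadium-catalysed epoxidation: only C1=C2 is allylic to a free hydroxyl group, and in the A1,3-minimised transition state the C10 hydroxyl sits about 50° out of the alkene plane with the small C14 methyl inside and C9 outside, H3 eclipses the alkene so that attack is anti to the C3–O bond, and the C5 hydroxymethyl group lies on the same face, so all three elements should deliver oxygen to the face that gives the (1R,2S)-cis-oxirane.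

Step 14
Reactants: 21 (1R,2S,3S,4R)-bis-oxirane alcohol
Product: 22 bis-oxirane C5 aldehyde
Conditions: TEMPO (10 mol %), PhI(OAc)2, CH2Cl2, rt
Reagents that add atoms: none
Why: Oxoammonium (TEMPO) oxidation of the only primary alcohol gives an epoxy aldehyde that has no α-hydrogen and cannot epimerise, and neither oxirane is allylic at this stage.

Step 15
Reactants: 22 bis-oxirane C5 aldehyde
Product: 23 metathesis diene (vinyl groups on C4 and C7)
Conditions: Ph3PCH3Br, KN(SiMe3)2, THF, 0 °C; then 22 (one equivalent of ylide), −78 to 0 °C
Reagents that add atoms: methyltriphenylphosphonium bromide, C[P+](c1ccccc1)(c1ccccc1)c1ccccc1.[Br-]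
Why: Wittig methylenation: at −78 °C the aldehyde reacts much faster than the ylide adds to the acrylate, and the ylide is too weak a base to deprotonate the C10 hydroxyl group, so no Payne rearrangement is started.

Step 16
Reactants: 23 metathesis diene
Product: 24 (5Z)-ten-membered carbocycle, 2-(trimethylsilyl)ethyl ester
Conditions: second-generation Hoveyda–Grubbs catalyst (10 mol %), 1,4-benzoquinone (20 mol %), toluene (1 mM), 70 °C
Reagents that add atoms: none
Why: Ring-closing metathesis of the two monosubstituted alkenes, with the 1,1-disubstituted acrylate and the trisubstituted angelate left out: the two cis-oxiranes fold the chain so that C5 and C6 come close, and a ten-membered ring that already holds two cis-fused oxiranes next to the new bond should accept only the Z-alkene.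

Step 17
Reactants: 24 (5Z)-ten-membered carbocycle, 2-(trimethylsilyl)ethyl ester
Product: 25 (5Z)-epoxy acid
Conditions: Bu4NF, THF, 0 °C; then cold 0.1 M HCl to pH 4; used at once
Reagents that add atoms: none
Why: Fluoride-induced fragmentation of the 2-(trimethylsilyl)ethyl ester (β-elimination of ethene) frees the acid without strong acid or hydroxide, so the oxiranes, the angelate and the acrylate unit survive.

Step 18
Reactants: 25 (5Z)-epoxy acid
Product: 26 target, (1R,2R,3R,4Z,6S,7R,8S,10R)-8-angeloyloxy-1,2-epoxy-3,10-dihydroxygermacra-4,11(13)-dien-12,6-olide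
Conditions: Pd2(dba)3·CHCl3 (5 mol %), PPh3 (40 mol %), THF, rt
Reagents that add atoms: none
Why: Zerovalent palladium ionises the tertiary allylic C4–O bond of the vinyl oxirane from the face opposite to the oxygen and gives an η3-allyl complex over C4–C5–C6 plus a C3 alkoxide, which at once takes the proton of the C12 acid, and the carboxylate then attacks C6 on the face opposite to the metal, so that the whole event is a redox-neutral isomerisation by double inversion (net syn-1,4 opening). The closest known reaction type is the Tsuji–Trost 1,4-addition of carboxylic acids to cyclic 1,3-diene monoepoxides, which gives cis-4-acyloxyalk-2-en-1-ols, together with the palladium-catalysed lactonisation of allylic esters that carry a free acid. The one ring that closes is the γ-lactone (O, C12, C11, C7, C6), by a 5-exo attack with the allyl unit outside the new ring, whereas attack at C4 would need a seven-membered ring at a fully substituted carbon. C6 is the only new stereocentre and is set by chirality transfer from C4: the oxirane oxygen and the acrylic acid arm on C7 lie on the same face of the all-cis ring, so the metal binds the other face and the tethered carboxylate can reach C6 only from its own face, which gives 6S and the cis-fused lactone, while C3 keeps its C–O bond and configuration. The 4Z geometry follows from the cis-oxirane and the 5Z alkene, which make C3 and C7 the two anti substituents of a U-shaped allyl unit held in the ten-membered ring. The step needs chemoselectivity between the two oxiranes and among three oxygen nucleophiles, and the substrate secures it because only the C3–C4 oxirane is allylic, because the proton transfer leaves the carboxylate as the only anion (no 3,6-ether bridge, no Payne shift toward the C1–C2 oxirane), and because re-ionisation of the allylic lactone only regenerates the same complex.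

Compound list
1 | (E)-3-methylpent-2-en-4-yn-1-ol | C#C/C(C)=C/CO | starting material
2 | [(2S,3S)-3-ethynyl-3-methyloxiran-2-yl]methanol | OC[C@@H]1O[C@@]1(C)C#C | intermediate
3 | (3R)-3-methylpent-4-yne-1,3-diol | OCC[C@@](C)(O)C#C | intermediate
4 | (3R)-3-hydroxy-3-methylpent-4-ynal | O=CC[C@@](C)(O)C#C | intermediate
5 | acryloyl chloride | C=CC(=O)Cl | starting material
6 | 2-(trimethylsilyl)ethanol | C[Si](C)(C)CCO | starting material
7 | 2-(trimethylsilyl)ethyl acrylate | C=CC(=O)OCC[Si](C)(C)C | intermediate
8 | acrolein | C=CC=O | starting material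
9 | racemic 2-(trimethylsilyl)ethyl 3-hydroxy-2-methylidenepent-4-enoate | C=CC(O)C(=C)C(=O)OCC[Si](C)(C)C | intermediate
10 | 2-(trimethylsilyl)ethyl (2Z)-2-(bromomethyl)penta-2,4-dienoate | BrC/C(C(=O)OCC[Si](C)(C)C)=C\C=C | intermediate
11 | C8 trimethylsilyl ether of 12 (not isolated) | C=C(C(=O)OCC[Si](C)(C)C)[C@@H](C=C)[C@H](O[Si](C)(C)C)C[C@@](C)(O)C#C | intermediate
12 | 2-(trimethylsilyl)ethyl (3R,4R,6R)-3-ethenyl-4,6-dihydroxy-6-methyl-2-methylideneoct-7-ynoate (7R,8R,10R) | C=C(C(=O)OCC[Si](C)(C)C)[C@@H](C=C)[C@H](O)C[C@@](C)(O)C#C | intermediate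
13 | angelic acid, (2Z)-2-methylbut-2-enoic acid | C/C=C(/C)C(=O)O | starting material
14 | 2-(trimethylsilyl)ethyl (3R,4S,6R)-3-ethenyl-6-hydroxy-6-methyl-4-{[(2Z)-2-methylbut-2-enoyl]oxy}-2-methylideneoct-7-ynoate (7R,8S,10R) | C=C(C(=O)OCC[Si](C)(C)C)[C@@H](C=C)[C@@H](OC(=O)/C(C)=C\C)C[C@@](C)(O)C#C | intermediate
15 | prop-2-yn-1-ol | C#CCO | starting material
16 | (Z)-alkenylmagnesium bromide bromomagnesium alkoxide (not isolated) | C/C(CO[Mg]Br)=C/[Mg]Br | intermediate
17 | (Z)-3-iodo-2-methylprop-2-en-1-ol | I/C=C(/C)CO | intermediate
18 | 2-(trimethylsilyl)ethyl (3R,4S,6R,9Z)-3-ethenyl-6,11-dihydroxy-6,10-dimethyl-4-{[(2Z)-2-methylbut-2-enoyl]oxy}-2-methylideneundec-9-en-7-ynoate | C=C(C(=O)OCC[Si](C)(C)C)[C@@H](C=C)[C@@H](OC(=O)/C(C)=C\C)C[C@@](C)(O)C#C/C=C(/C)CO | intermediate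
19 | 2-(trimethylsilyl)ethyl (3R,4S,6R)-3-ethenyl-6-hydroxy-8-[(2S,3R)-3-(hydroxymethyl)-3-methyloxiran-2-yl]-6-methyl-4-{[(2Z)-2-methylbut-2-enoyl]oxy}-2-methylideneoct-7-ynoate | C=C(C(=O)OCC[Si](C)(C)C)[C@@H](C=C)[C@@H](OC(=O)/C(C)=C\C)C[C@@](C)(O)C#C[C@@H]1O[C@]1(C)CO | intermediate
20 | (7Z)-oct-7-enoate analogue of 19 (Z C1=C2; 3S,4R,7R,8S,10R) | C=C(C(=O)OCC[Si](C)(C)C)[C@@H](C=C)[C@@H](OC(=O)/C(C)=C\C)C[C@@](C)(O)/C=C\[C@@H]1O[C@]1(C)CO | intermediate
21 | 2-(trimethylsilyl)ethyl (3R,4S,6R)-3-ethenyl-6-hydroxy-6-{(2R,3S)-3-[(2S,3R)-3-(hydroxymethyl)-3-methyloxiran-2-yl]oxiran-2-yl}-4-{[(2Z)-2-methylbut-2-enoyl]oxy}-2-methylideneheptanoate (1R,2S,3S,4R,7R,8S,10R) | C=C(C(=O)OCC[Si](C)(C)C)[C@@H](C=C)[C@@H](OC(=O)/C(C)=C\C)C[C@@](C)(O)[C@@H]1O[C@@H]1[C@@H]1O[C@]1(C)CO | intermediate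
22 | C5 aldehyde of 21, with a (2S,3S)-3-formyl-3-methyloxiran-2-yl end group (1R,2S,3S,4S,7R,8S,10R) | C=C(C(=O)OCC[Si](C)(C)C)[C@@H](C=C)[C@@H](OC(=O)/C(C)=C\C)C[C@@](C)(O)[C@@H]1O[C@@H]1[C@@H]1O[C@]1(C)C=O | intermediate
23 | diene with a (2S,3R)-3-ethenyl-3-methyloxiran-2-yl end group (1R,2S,3S,4R,7R,8S,10R) | C=C(C(=O)OCC[Si](C)(C)C)[C@@H](C=C)[C@@H](OC(=O)/C(C)=C\C)C[C@@](C)(O)[C@@H]1O[C@@H]1[C@@H]1O[C@]1(C)C=C | intermediate
24 | 2-(trimethylsilyl)ethyl 2-[(1R,2S,3S,4R,5Z,7R,8S,10R)-8-angeloyloxy-1,2:3,4-diepoxy-10-hydroxygermacr-5-en-7-yl]acrylate | C=C(C(=O)OCC[Si](C)(C)C)[C@H]1/C=C\[C@@]2(C)O[C@H]2[C@H]3O[C@H]3[C@](C)(O)C[C@@H]1OC(=O)/C(C)=C\C | intermediate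
25 | 2-[(1R,2S,3S,4R,5Z,7R,8S,10R)-8-angeloyloxy-1,2:3,4-diepoxy-10-hydroxygermacr-5-en-7-yl]acrylic acid | C=C(C(=O)O)[C@H]1/C=C\[C@@]2(C)O[C@H]2[C@H]3O[C@H]3[C@](C)(O)C[C@@H]1OC(=O)/C(C)=C\C | intermediate
26 | (1R,2R,3R,4Z,6S,7R,8S,10R)-8-angeloyloxy-1,2-epoxy-3,10-dihydroxygermacra-4,11(13)-dien-12,6-olide | C=C1C(=O)O[C@H]2/C=C(/C)[C@@H](O)[C@H]3O[C@H]3[C@](C)(O)C[C@H](OC(=O)/C(C)=C\C)[C@@H]12 | target

Total step count: 18. Longest linear sequence: 14 steps (1, 2, 3, 7, 8, 10–18).

Steps most likely to fail

Step 16 (ring-closing metathesis). Ruthenium may load slowly on the vinyl group at the fully substituted oxirane carbon C4, and the ester carbonyl may chelate the C6 carbene. Oligomerisation or double-bond migration could then overtake closure of the strained ring. The fallback is a relay ring closure, in which the substrate brings the catalyst to C5 instead of relying on direct initiation. It sets out from aldehyde 22. In place of the methylenation, 22 undergoes a Z-selective Wittig reaction with the ylide of hex-5-enyltriphenylphosphonium bromide (KN(SiMe3)2, THF, −78 °C) and gives the relay triene F1. The second-generation Hoveyda–Grubbs catalyst enters at the unhindered terminal alkene, expels cyclopentene, is thereby placed on C5 and closes onto the C7 vinyl group. The sequence comes back to the route at 24.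

Step 8 (Mitsunobu inversion). The activated C8 oxygen may be lost by elimination toward the doubly allylic C7–H, or the neighbouring ester carbonyl may participate, in place of clean SN2 displacement by angelate. The fallback replaces substitution by oxidation, hydroxyl-directed reduction and acylation with retention. It sets out from 12. Dess–Martin periodinane (NaHCO3, CH2Cl2, 0 °C) gives the β-hydroxy ketone F2, which is reduced at once by the Evans–Saksena method (Me4NBH(OAc)3, MeCN/AcOH, −30 °C). Hydride is delivered from boron bound to O10 through a chair with the C14 methyl equatorial and the slim ethynyl group axial. This should give the (8S)-diol F3, with O8 and O10 syn along the C7–C1 chain. A Yamaguchi-type esterification of the secondary hydroxyl group with angelic acid 13 follows (2,4,6-trichlorobenzoyl chloride, Et3N, then F3, toluene, 80 °C, no DMAP). The sequence comes back to the route at 14.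

Step 18 (key lactonisation). The ring may fail to adopt the U-shaped allyl geometry, so that ionisation is sluggish. The allyl complex may also lose a β-hydride, undergo syn–anti isomerisation before capture, or be captured by O3 in place of the carboxylate. The fallback forms the same O–C6 bond by halolactonisation and then transposes reductively. It sets out from 25. Iodine (NaHCO3, MeCN, 0 °C) adds to the 5Z alkene from the face opposite to the tethered carboxylate, which closes the five-membered ring at C6, the alkene carbon remote from the electron-poor oxirane carbon, and gives the iodolactone F4. Zinc dust (EtOH/AcOH, 0 °C) then brings about the reductive opening of the β-iodo oxirane. The C5–I and C4–O bonds are anti in the ring, so the 4Z alkene and the free C3 hydroxyl group result. The sequence comes back to the route at 26.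

Further compounds
F1 | step 16 | relay triene, 23 with a (Z)-hepta-1,6-dienyl group on C4 in place of vinyl | C=C(C(=O)OCC[Si](C)(C)C)[C@@H](C=C)[C@@H](OC(=O)/C(C)=C\C)C[C@@](C)(O)[C@@H]1O[C@@H]1[C@@H]1O[C@]1(C)/C=C\CCCC=C
F2 | step 8 | 2-(trimethylsilyl)ethyl (3R,6R)-3-ethenyl-6-hydroxy-6-methyl-2-methylidene-4-oxooct-7-ynoate | C=C(C(=O)OCC[Si](C)(C)C)[C@@H](C=C)C(=O)C[C@@](C)(O)C#C
F3 | step 8 | 2-(trimethylsilyl)ethyl (3R,4S,6R)-3-ethenyl-4,6-dihydroxy-6-methyl-2-methylideneoct-7-ynoate | C=C(C(=O)OCC[Si](C)(C)C)[C@@H](C=C)[C@@H](O)C[C@@](C)(O)C#C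
F4 | step 18 | (1R,2S,3S,4S,5S,6R,7R,8S,10R)-8-angeloyloxy-1,2:3,4-diepoxy-10-hydroxy-5-iodogermacr-11(13)-en-12,6-olide | C=C1C(=O)O[C@H]2[C@H](I)[C@@]3(C)O[C@H]3[C@H]4O[C@H]4[C@](C)(O)C[C@H](OC(=O)/C(C)=C\C)[C@@H]12
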